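All runs are simulated for an exercise, and the scatter is random.

At late times the target was falling in both earlier runs: grey went from 55% at 5.00 min to 43% at 8.00 min, and teal from 44% at 4.00 min to 35% at 8.00 min. So I expected that stretching the feed of partner from 6.0 min to 12 min or 25 min would let the target form later and lose less, though the feed might not be through by the harvest. I had to choose the feed for the next flask, harvested at 8.0 min.

| flask | starting material | partner | remark | time |
|---|---|---|---|---|
| grey | 0.050 M | 0.25 M (fed, over 6.0 min) | run made earlier; the fed solution adds 0.25 times the starting volume |  |
| teal | 0.075 M | 0.25 M (fed, over 6.0 min) | run made earlier; the fed solution adds 0.25 times the starting volume |  |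
| ash | 0.10 M | 0.250 M (fed, over 6.0 min) | the fed solution adds 0.25 times the starting volume | 8.0 min |
| larch | 0.10 M | 0.250 M (fed, over 12 min) | the fed solution adds 0.25 times the starting volume | 8.0 min |
| oak | 0.10 M | 0.250 M (fed, over 25 min) | the fed solution adds 0.25 times the starting volume | 8.0 min |

| run | time / min | target / % | starting material / % |
|---|---|---|---|
| grey | 1.50 | 19 | 54 |
| grey | 3.00 | 49 | 17 |
| grey | 5.00 | 55 | 0 |
| grey | 6.00 | 50 | 5 |
| grey | 8.00 | 43 | 0 |
| teal | 0.667 | 2 | 82 |
| teal | 1.33 | 12 | 64 |
| teal | 2.50 | 31 | 27 |
| teal | 4.00 | 44 | 6 |
| teal | 8.00 | 35 | 4 |

(readings scatter by 2 percentage points)

* amount of target at the end, in percent of the starting material charged for ash, larch, oak, in this order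
* the shape of the row from first to last (hardly changes / falls all the way / falls, then rises / rises all the way / rises, then falls)

- amounts are per litre of the starting volume; all of the dose is in the solution fed
- percentages count the whole charge, also what has not yet gone in
- "hardly changes" means that all values lie within two and a half points (for a concentration: within two and a half percent of the largest)

I read both falls as first-order losses and took their mean:

k(grey) = 0.0820 min⁻¹
k(teal) = 0.0572 min⁻¹
k(mean) = 0.0696 min⁻¹

Then I replaced the formation curve by its mean. Partner enters at a steady rate, so I let the target form evenly until the equivalence time, when the partner fed equals the starting material charged. Before that moment, the partner fed so far is the limiting reagent.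

ash: 2.40 min
larch: 4.80 min
oak: 10.0 min

Oak reaches equivalence later than the harvest, so by then its feed covers 80.0% of the charge. In this picture, the mean age of the target at harvest is the harvest time less half the forming time. Multiplying the share reached by the survival over that age gave the keep factor:

ash: 0.623
larch: 0.677
oak: 0.606

The mean has an error. Grey at 1.50 min was past its equivalence time of 1.20 min, yet its reading still showed 54% of the starting material, so in grey the reaction trailed the feed. I therefore used keep factors as ratios between flasks, not as yields. Larch stood highest, so I chose the 12 min feed.

The forecast gave 30%, 44% and 40%, a row that rises, then falls, with “a side loss of second order in the intermediate” among its grounds.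

The flask gave 31.5%, 34.3% and 28.9%, a row that rises, then falls.

    starting material ⇌ dormant form (K = 0.690, k = 0.00200 s⁻¹)
    intermediate → target (k = 0.0260 s⁻¹)
    starting material + partner → intermediate + released group (k = 0.220 L mol⁻¹ s⁻¹)
    target + released group → side product B (k = 0.0800 L mol⁻¹ s⁻¹)
    intermediate → side product A (k = 0.00320 s⁻¹)

Larch gave the most target, and its ratio to ash was 1.09, with 1.09 from the keep factors. On oak, the keep factors gave 0.895 of larch and the flask gave 0.843. At 8.00 min oak held 21.2% as starting material and 23.0% as dormant form, together 44.2%, against the 20.0% that its feed had not covered.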